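**Retrosynthetic overview**
1. Target ⇒ (2S)-pinocembrin + trans-epoxy lactone (6S)-6-[(2S,3S)-3-phenyloxiran-2-yl]-5,6-dihydro-2H-pyran-2-one. The benzylic C8–O(aryl) bond is made last, by a syn (retentive) boron-mediated transfer of the 7-phenol oxygen to the oxirane.
2. Epoxy lactone ⇒ acrylate of the epoxy homoallylic alcohol (ring-closing metathesis closes the dihydropyranone).
3. Epoxy alcohol ⇒ (S)-dienol by matched Sharpless epoxidation (forms the oxirane, sets C7 and C8).
4. (S)-Dienol ⇒ cinnamaldehyde + allylboronate (catalytic asymmetric allylboration, sets C6).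
5. Ring order: oxirane (step 2), dihydropyranone (step 4), oxirane opened (step 5). Both flavanone rings and the flavanone C2 centre are bought with pinocembrin.

Assumption: (2S)-pinocembrin is bought as the single natural enantiomer. The side chain carries lactone numbering (C6 ring carbinol carbon, C7 side-chain carbinol carbon, C8 benzylic carbon), so the target reads 6S,7S,8S with a 2S flavanone.

Step 1
Reactants: 1 (E)-cinnamaldehyde; 2 allylboronic acid pinacol ester
Product: 4 (1E,3S)-1-phenylhexa-1,5-dien-3-ol, via pinacol borate ester 3 (not isolated)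
Conditions: 2 (1.2 equiv), (S)-TRIP [(S)-3,3'-bis(2,4,6-triisopropylphenyl)-1,1'-binaphthyl-2,2'-diyl hydrogen phosphate] (5 mol%), PhMe, −30 °C; aq NaHCO3 work-up
Reagents that add atoms: none
Why: Chiral phosphoric acid-catalysed allylboration through a closed chair transition state, in which the (S)-acid hydrogen-bonds the boronate oxygen and the formyl hydrogen so that the allyl group adds 1,2 to the Si face of the enal and sets the carbinol carbon (C6) as S; the first-formed borate 3 is hydrolysed on work-up.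

Step 2
Reactants: 4 (1E,3S)-1-phenylhexa-1,5-dien-3-ol
Product: 5 (1S)-1-[(2S,3S)-3-phenyloxiran-2-yl]but-3-en-1-ol
Conditions: Ti(OiPr)4 (10 mol%), L-(+)-diisopropyl tartrate (12 mol%), tBuOOH (1.5 equiv, decane), 4 Å MS, CH2Cl2, −20 °C
Reagents that add atoms: tert-butyl hydroperoxide, CC(C)(C)OO
Why: Sharpless asymmetric epoxidation of a secondary (E)-allylic alcohol in its matched sense: with L-(+)-tartrate the (S)-carbinol is the fast-reacting enantiomer and gives the erythro (anti) epoxy alcohol, which sets both oxirane carbons (C7, C8) as S, leaves the isolated terminal alkene untouched and upgrades the ee because residual (R)-4 reacts about a hundred times more slowly.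

Step 3
Reactants: 5 (1S)-1-[(2S,3S)-3-phenyloxiran-2-yl]but-3-en-1-ol; 6 acryloyl chloride
Product: 7 (1S)-1-[(2S,3S)-3-phenyloxiran-2-yl]but-3-en-1-yl prop-2-enoate
Conditions: 6 (1.5 equiv), Et3N (2 equiv), DMAP (5 mol%), CH2Cl2, 0 °C
Reagents that add atoms: none
Why: DMAP-catalysed O-acylation of a secondary alcohol by an acid chloride under amine-buffered conditions at 0 °C, which the acid-sensitive aryl oxirane tolerates; no stereocentre is touched.

Step 4
Reactants: 7 (1S)-1-[(2S,3S)-3-phenyloxiran-2-yl]but-3-en-1-yl prop-2-enoate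
Product: 8 (6S)-6-[(2S,3S)-3-phenyloxiran-2-yl]-5,6-dihydro-2H-pyran-2-one
Conditions: second-generation Grubbs catalyst RuCl2(=CHPh)(H2IMes)(PCy3) (3 mol%), CH2Cl2 (5 mM), 40 °C
Reagents that add atoms: none
Why: Ring-closing metathesis between the terminal alkene and the acrylate closes the six-membered α,β-unsaturated lactone (ring alkene necessarily Z) with loss of ethene; the oxirane and the three stereocentres are inert to the ruthenium carbene.

Step 5
Reactants: 8 (6S)-6-[(2S,3S)-3-phenyloxiran-2-yl]-5,6-dihydro-2H-pyran-2-one; 9 (2S)-pinocembrin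
Product: 12 (6S)-6-[(1S,2S)-1-hydroxy-2-phenyl-2-{[(2S)-5-hydroxy-4-oxo-2-phenyl-3,4-dihydro-2H-chromen-7-yl]oxy}ethyl]-5,6-dihydro-2H-pyran-2-one, via bis(diphenylboryl) pinocembrin 10 (not isolated), via boron-bound ether adduct 11 (not isolated)
Conditions: 9 (1.2 equiv), (Ph2B)2O (1.2 equiv), 4 Å MS, PhMe, 60 °C, 1 h; then 8, CH2Cl2, −40 → 0 °C; then 1 M aq HCl/THF, rt
Reagents that add atoms: none
Why: Proposed new method: the tricoordinate 7-O–BPh2 boron of 10 binds the oxirane oxygen of 8, the benzylic C8–O bond ionises inside the resulting borate contact ion pair (phenyl-stabilised cation) and the boron-bound 7-aryloxide is handed to C8 through a five-membered SNi transition state on the face the oxirane oxygen has just left, so the C8–O bond forms with retention and the (7S,8S)-trans-oxirane gives the threo 7S,8S hydroxy ether (an ordinary SN2 phenolysis would give the 8R epimer), while the 5-O/C4=O diphenylboron chelate blocks the second phenol, damps ring A against Friedel–Crafts attack and the base-free medium spares the flavanone C2 centre; closest known reaction type: boron-mediated aglycon delivery, the 1,2-cis-selective SNi opening of 1,2-anhydro sugars by borinic or boronic esters, here moved from an anomeric to a benzylic oxirane carbon and to a phenol donor.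

**Compound list**
1 | (E)-cinnamaldehyde, (2E)-3-phenylprop-2-enal | O=C/C=C/c1ccccc1 | starting material
2 | allylboronic acid pinacol ester, 4,4,5,5-tetramethyl-2-(prop-2-en-1-yl)-1,3,2-dioxaborolane | C=CCB1OC(C)(C)C(C)(C)O1 | starting material
3 | pinacol borate of 4, 4,4,5,5-tetramethyl-2-{[(1E,3S)-1-phenylhexa-1,5-dien-3-yl]oxy}-1,3,2-dioxaborolane | C=CC[C@H](OB1OC(C)(C)C(C)(C)O1)/C=C/c1ccccc1 | intermediate
4 | (1E,3S)-1-phenylhexa-1,5-dien-3-ol | C=CC[C@H](O)/C=C/c1ccccc1 | intermediate
5 | (1S)-1-[(2S,3S)-3-phenyloxiran-2-yl]but-3-en-1-ol (erythro epoxy alcohol, trans-oxirane) | C=CC[C@H](O)[C@@H]1O[C@H]1c1ccccc1 | intermediate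
6 | acryloyl chloride, prop-2-enoyl chloride | C=CC(=O)Cl | starting material
7 | (1S)-1-[(2S,3S)-3-phenyloxiran-2-yl]but-3-en-1-yl prop-2-enoate | C=CC[C@H](OC(=O)C=C)[C@@H]1O[C@H]1c1ccccc1 | intermediate
8 | (6S)-6-[(2S,3S)-3-phenyloxiran-2-yl]-5,6-dihydro-2H-pyran-2-one | O=C1C=CC[C@@H]([C@@H]2O[C@H]2c2ccccc2)O1 | intermediate
9 | (2S)-pinocembrin, (2S)-5,7-dihydroxy-2-phenyl-2,3-dihydro-4H-chromen-4-one | Oc1cc(O)c2c(c1)O[C@H](c1ccccc1)CC2=O | starting material
10 | (2S)-5,7-bis-O-(diphenylboryl)pinocembrin: 7-O–BPh2 borinic ester, 5-O–BPh2 chelated by the C4 carbonyl oxygen | c1ccccc1B(c1ccccc1)Oc1cc(O[B-]3(c4ccccc4)c4ccccc4)c2c(c1)O[C@H](c1ccccc1)CC2=[O+]3 | intermediate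
11 | O-diphenylborinate of 12 at the C7 hydroxyl, still carrying the 5-O/C4=O diphenylboron chelate on the flavanone | O=C1C=CC[C@@H]([C@H](OB(c2ccccc2)c2ccccc2)[C@@H](Oc2cc(O[B-]4(c5ccccc5)c5ccccc5)c3c(c2)O[C@H](c2ccccc2)CC3=[O+]4)c2ccccc2)O1 | intermediate
12 | (6S)-6-[(1S,2S)-1-hydroxy-2-phenyl-2-{[(2S)-5-hydroxy-4-oxo-2-phenyl-3,4-dihydro-2H-chromen-7-yl]oxy}ethyl]-5,6-dihydro-2H-pyran-2-one | O=C1C=CC[C@@H]([C@H](O)[C@@H](Oc2cc(O)c3c(c2)O[C@H](c2ccccc2)CC3=O)c2ccccc2)O1 | target

**Step count and risks**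
Total step count: 5. Longest linear sequence: 5 steps (1 → 4 → 5 → 7 → 8 → 12); 9 is bought and enters in the last step.

Steps most likely to fail:

Step 5 (the proposed new step). The borate-bound benzylic cation may undergo a 1,2-hydride shift to the benzyl ketone (Meinwald-type), may leak to anti opening by a second borinate, or may not ionise at all with a Ph2B Lewis acid. The acid work-up may also cleave the 5-O/C4=O boron chelate only slowly. The fallback uses known chemistry, sets out from 8 (with 9) and comes back at 12; it reaches the same net retention at C8 by two separate SN2 inversions. Acid hydrolysis of 8 (cat. HClO4, THF/H2O, 0 °C) opens the oxirane at the benzylic carbon with inversion to the erythro diol (6S)-6-[(1R,2R)-1,2-dihydroxy-2-phenylethyl]-5,6-dihydro-2H-pyran-2-one F1. SOCl2/Et3N (CH2Cl2, 0 °C) gives the cyclic sulfite (6S)-6-[(4S,5R)-2-oxido-5-phenyl-1,3,2-dioxathiolan-4-yl]-5,6-dihydro-2H-pyran-2-one F2. A brief RuCl3 (cat.)/NaIO4 oxidation (MeCN/H2O, 0 °C, minutes, so that the electron-poor lactone alkene survives) gives the cyclic sulfate (6S)-6-[(4S,5R)-2,2-dioxido-5-phenyl-1,3,2-dioxathiolan-4-yl]-5,6-dihydro-2H-pyran-2-one F3. The 7-phenoxide of 9 (K2CO3, acetone, rt) opens F3 at the benzylic carbon with the second inversion to the potassium alkyl sulfate of the target F4, which cat. H2SO4/H2O in THF hydrolyses to 12.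

Step 2. The 3-aryl-2,3-epoxy alcohol can be opened at the benzylic carbon by the titanium alkoxide medium, and conversion control matters for the ee upgrade. The fallback sets out from 4 and comes back at 8; it moves the epoxidation to the lactone stage and uses reagent control. Acryloylation of 4 with 6 (Et3N, DMAP, CH2Cl2, 0 °C) gives (1E,3S)-1-phenylhexa-1,5-dien-3-yl prop-2-enoate F5. Ring-closing metathesis with the same ruthenium catalyst gives (6S)-6-[(E)-2-phenylethenyl]-5,6-dihydro-2H-pyran-2-one F6. A dioxirane epoxidation of the electron-rich styryl alkene then gives 8, using the enantiomer of the D-fructose-derived Shi ketone (made from L-sorbose), KHSO5, K2CO3 buffer, MeCN/dimethoxymethane/H2O, 0 °C, with short contact to limit lactone hydrolysis.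

Step 1. The ee with a conjugated enal may fall short, and the chiral acid is costly. The fallback sets out from 1 and comes back at 5; it replaces asymmetric catalysis by a kinetic resolution. CH2=CHCH2MgBr (THF, −78 °C) adds 1,2 to 1 to give racemic (1E)-1-phenylhexa-1,5-dien-3-ol F7. The step 2 conditions with only 0.6 equiv tBuOOH epoxidise the (S)-half to 5 (at most 50%) and leave (1E,3R)-1-phenylhexa-1,5-dien-3-ol F8, which is separated by chromatography.

**Further compounds**
F1 | step 5 | (6S)-6-[(1R,2R)-1,2-dihydroxy-2-phenylethyl]-5,6-dihydro-2H-pyran-2-one (erythro diol) | O=C1C=CC[C@@H]([C@H](O)[C@H](O)c2ccccc2)O1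
F2 | step 5 | (6S)-6-[(4S,5R)-2-oxido-5-phenyl-1,3,2-dioxathiolan-4-yl]-5,6-dihydro-2H-pyran-2-one (cyclic sulfite, both sulfur epimers) | O=C1C=CC[C@@H]([C@@H]2OS(=O)O[C@@H]2c2ccccc2)O1
F3 | step 5 | (6S)-6-[(4S,5R)-2,2-dioxido-5-phenyl-1,3,2-dioxathiolan-4-yl]-5,6-dihydro-2H-pyran-2-one (cyclic sulfate) | O=C1C=CC[C@@H]([C@@H]2OS(=O)(=O)O[C@@H]2c2ccccc2)O1
F4 | step 5 | potassium (1S,2S)-1-[(2S)-6-oxo-3,6-dihydro-2H-pyran-2-yl]-2-phenyl-2-{[(2S)-5-hydroxy-4-oxo-2-phenyl-3,4-dihydro-2H-chromen-7-yl]oxy}ethyl sulfate | O=C1C=CC[C@@H]([C@H](OS(=O)(=O)[O-])[C@@H](Oc2cc(O)c3c(c2)O[C@H](c2ccccc2)CC3=O)c2ccccc2)O1.[K+]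
F5 | step 2 | (1E,3S)-1-phenylhexa-1,5-dien-3-yl prop-2-enoate | C=CC[C@H](OC(=O)C=C)/C=C/c1ccccc1
F6 | step 2 | (6S)-6-[(E)-2-phenylethenyl]-5,6-dihydro-2H-pyran-2-one, (S)-goniothalamin | O=C1C=CC[C@@H](/C=C/c2ccccc2)O1
F7 | step 1 | racemic (1E)-1-phenylhexa-1,5-dien-3-ol | C=CCC(O)/C=C/c1ccccc1
F8 | step 1 | (1E,3R)-1-phenylhexa-1,5-dien-3-ol (unreacted enantiomer) | C=CC[C@@H](O)/C=C/c1ccccc1
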